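The amounts asked for are shares of the J charged, J being the limiting reagent in each flask, and you can rank them by hand if you count turnovers.

all flasks: J 0.10 M; time 50 min

| charge | G |
|---|---|
| green | 0.150 M |
| teal | 0.220 M |
| red | 0.340 M |

    J + G ⇌ J.G (K1 = 10 /M, k1 = 0.0192 /M/s)
    J.G ⇌ D + X (K2 = 1.91 M, k2 = 0.00116 /s)
    D ⇌ E (K3 = 2.25, k3 = 9.70 × 10⁻⁴ /s)
    J.G → L (k4 = 1.09 × 10⁻⁴ /s)
    J ⇌ Q (K5 = 0.657, k5 = 0.00807 /s)

- which of these there is most of at the end, counted by the J in it, green (E / J / J.G / D)
- which of these there is most of at the end, counted by the J in it, teal (E / J / J.G / D)
- which of these there is most of at the end, counted by the J in it, red (E / J / J.G / D)
- the largest of these amounts at the end, in percent of the J charged, green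
- the largest of these amounts at the end, in percent of the J charged, teal
- the largest of these amounts at the end, in percent of the J charged, red

Follow a charge of J along its road. In green, with J and Q balanced, 60.4% of that pool is free J, and the binding, counted forward at the G charged, turns over 5.21 times in the run, which is more often than the later steps turn over. Teal and red hold more G, so I count the road after the binding. There a J.G waits on average 14.4 min to become D, and that D waits 17.2 min to become E. The leak to L is minor, because the rate constant towards D is ten times the one towards L.

Call n the number of times these two waits, added, fit into the time of reading, 1.58. It counts passages from J.G to E with both steps taken forward and the time spent on binding left out, so it is a rough count. In a flask like these, I expect E to lead D above one and D to lead E below one. Here n is above one in each flask, so I commit to E as the largest in green, teal and red.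

Is one number enough? For the ranking I take it to be, but not for the height, since n holds no G. The binding constant times G at the start is 1.5 in green and larger in red, at 3.40. I therefore expect E to climb from green to red, by an amount this reckoning does not give.

The forecast names E, E and E at 34%, 40% and 45%, holding that "D has passed most of its flux on to E".

The flasks give E at 33.0% in green, E at 40.0% in teal and E at 46.4% in red. D comes next in green, teal and red, at 24.2%, 28.2% and 30.7%. Now carry n to the red flask read early, at 20 min: the two waits fit 0.634 times, below one, and there the lead has changed hands, with D at 30.0% against E at 17.6%.

All constants are made up, and the outcome is calculated.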